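The numbers in the tables stem from a simulated flask on assumed constants.

- At 0.417 d the teal run already holds 66.9% open dimer against 12.7% ring, so the two products race for one starting material, and the question for the flask is how that race shifts with the charge.

- teal: starting material 40 mM; run made earlier
- flask: starting material 20 mM; time 15 d

teal run (percent of the starting material charged)

| time / d | open dimer / % | ring / % |
|---|---|---|
| 0.417 | 66.9 | 12.7 |
| 0.833 | 69.6 | 15.5 |
| 1.25 | 69.2 | 18.0 |
| 1.67 | 67.1 | 19.5 |
| 2.00 | 65.8 | 20.9 |
| 2.50 | 63.2 | 21.9 |
| 3.00 | 62.1 | 23.6 |

(scatter of a reading: 0.5 percentage points)

* time, not beyond 15 d, at which the flask holds most open dimer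
* the amount of open dimer, in percent of the starting material charged, at that time
* earliest time at which at least nineteen twentieths of that best amount are there, in d
* latest time at which they still are, in d

- in percentages every species weighs as the starting material in it: one open dimer counts as two
- a reading or a percentage of ring counts all its forms, free or not

- The reckoning here treats ring as a small correction to the second-order fall of [starting material], and takes starting material as what the two columns leave. Ring share is then roughly the natural logarithm of the inverse free share, divided by the race number, which is the rate of starting material into open dimer over its rate into ring at the charge, a selectivity factor; read from the first teal reading, with its scatter, this rough form gives 12.5.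
- Reckoned with no undoing of open dimer, ring ends near the logarithm of one plus the race number, over the race number, which gives an estimated ceiling on open dimer of 79.2% for teal, and the highest teal reading, 69.6%, lies 9.6 percentage points below it.
- Amount by hand: assuming ring forms from one molecule and open dimer from two, the race number follows the charge, so 20 mM makes it 6.26, the ceiling 68.3%, and, with the teal gap carried over unchanged, the best 58.7%.
- Time by hand: teal open dimer is already falling from 69.6% at 0.833 d to 62.1% at 3.00 d, so a longer run should leave the best where it is.
- The forecast gives 58% (52% to 65%) at 1.1 d (0.8 d to 1.8 d), open at 0.55 d (0.4 d to 0.8 d) and shut at 1.7 d (1.3 d to 3 d), reasoning that “equilibrium favours dimer less and the approach is slower”; its best lies a little below the reckoning here.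
- The flask gives 57.8% at 1.07 d, open at 0.556 d and shut at 2.10 d, later than the forecast's close. From teal, changing the amount moves the highest value from 69.9% to 57.8%, while changing the time leaves it at 69.9%.

    starting material + ring → side product (k = 1.20 /M/h)
    2 starting material ⇌ open dimer (K = 1000 /M, k = 4.30 /M/h)
    starting material → ring (k = 0.0340 /h)
    crystals ⇌ ring, rate k4*(cs4 - [ring]) while solid is left; crystals form when [ring] > cs4 (solubility = 12.0 mM, k = 0.740 /h)

- In the flask the estimated ceiling stands 10 points above the best, against 9.6 points in teal, and part of that distance comes from the undoing of open dimer into starting material: a run of the flask without it reaches 62.8% against 57.8%. In the neighbour flask charged with 5.0 mM the race number becomes 1.56 and the estimated ceiling 39.8%, which less the teal gap is 30.2%, and that neighbour flask's best is 30.5%.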